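All runs were computed with constants of no real substance.

Thursday's run ends with its links level, 42.6% at 8.00 min and 42.2% at 20.0 min, while Monday's links are still falling, from 92.0% to 85.1%, and in neither run do links and free first end groups add up to the charge.

in all of them: second end groups 0.168 M

| flask | first end groups | remark | time |
|---|---|---|---|
| Monday's | 0.080 M | run made earlier |  |
| Thursday's | 0.32 M | run made earlier |  |
| flask | 0.16 M |  | 15 min |

| run | time / min | links / % | first end groups / % |
|---|---|---|---|
| Monday's | 1.50 | 92.0 | 5.4 |
| Monday's | 5.00 | 91.3 | 3.0 |
| Monday's | 8.00 | 90.7 | 3.3 |
| Monday's | 12.0 | 87.2 | 3.2 |
| Monday's | 20.0 | 85.1 | 2.3 |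
| Thursday's | 4.00 | 46.9 | 22.2 |
| Thursday's | 8.00 | 42.6 | 12.2 |
| Thursday's | 10.0 | 43.9 | 12.1 |
| Thursday's | 15.0 | 41.7 | 9.5 |
| Thursday's | 20.0 | 42.2 | 9.6 |

(each reading ± 1 percentage point)

- the state of affairs at 15 min: stopped, and by what, or still going (the second end groups has run out first / forward and back rates have come level / it is still moving / all of the first end groups has reacted)
- amount of links at 15 min, in percent of the first end groups charged

- the reaction counts as stopped when no species that holds the first end groups changes by six tenths of a point or more over the second half of the time

Write L for links and A for free first end groups, as shares of the first end groups charged, and B for second end groups on the same scale. The missing share is what L and A leave of the charge. Its ratio to A reads 5.02 at Thursday's last reading and 5.48 at Monday's. The quotient L squared over A times B reads 18.0 on Thursday and 25.2 on Monday; with L unsquared the two runs differ by a factor of 2.78, so I keep the square.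

Now the flask in slow motion, with B charged at 1.05 of A. In the first instants the link step runs, and with nothing missing the quotient puts links at 82.8%, the kinetic level. Through the middle the missing share fills from free A, and links give ground as a correction to that level. At the end, with the ratio held as well, the quotient gives the resting share of links, 64.9%, the thermodynamic level. Between Thursday's quick levelling and Monday's long fall, I put this flask about two points above that at the asked time, still moving.

The forecast gives 66% and it is still moving, holding that “side products keep growing slowly”.

The flask gives 66.9% of links: it is still moving.

    first end groups + second end groups ⇌ links + by-product (K = 17.0, k = 7.60 M⁻¹ s⁻¹)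
    first end groups ⇌ dormant form (K = 4.60, k = 0.00520 s⁻¹)

At 15.0 min the half-life of second end groups by the forward link step alone is 0.14 min, while the slowest mode of this flask, as it stands then, has a half-life of 4.50 min, the longer of the two. Measured from the resting share, links in this flask stand 2 percentage points above it at 15.0 min, and in the neighbour flask, the same charge read at 6.0 min, they stand 7.2 points above it.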